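**Retrosynthetic overview**

- Target: (R)-2-[(Z)-henicos-12-enyl]-6-methyl-2,3-dihydro-4H-pyran-4-one. Ring atoms are called O1, C2 (the (R) stereocenter carrying the chain), C3, C4 (C=O), C5 (=CH) and C6 (C–CH3); side-chain carbons are primed.
- Enabling feature: the vinylogous ester O1–C6(CH3)=C5H–C4(=O) is an acetate C=O and a terminal C≡C in metathesised form, and O1 and C4 sit 1,3 to each other across C2–C3. The pyranone is therefore an isomer of an open-chain homopropargyl acetate.
- Disconnection 1 (last step, the only ring): C5=C6, with the acetyl oxygen passing to C4, by gold-catalysed alkyne–ester carbonyl metathesis of the (R)-homopropargyl acetate. A 1,3-dioxanium ring forms and opens again inside this step.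
- Disconnection 2: the O-acetyl group, then C3–C4 (acetylide on the (R)-chlorohydrin via its terminal epoxide).
- Disconnection 3: C1′–C2′, from (R)-epichlorohydrin (supplies C3, C2, C1′ and the configuration) and the C20 Z-alkenyl Grignard reagent made from commercial (Z)-icos-11-en-1-ol. The Z-alkene is bought, not made.

Key step: step 5

Remark: (Z)-icos-11-en-1-ol (cis-11-eicosenol) and (R)-epichlorohydrin are taken as articles of commerce.

**Step 1**
Reactants: 1 (Z)-icos-11-en-1-ol
Product: 2 (Z)-1-bromoicos-11-ene
Conditions: CBr4, PPh3, CH2Cl2, 0 °C to rt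
Reagents that add atoms: carbon tetrabromide, BrC(Br)(Br)Br
Why: Appel reaction of a primary alcohol, run under neutral conditions that should neither touch nor isomerise the remote Z-alkene.

**Step 2**
Reactants: 2 (Z)-1-bromoicos-11-ene; 3 (R)-epichlorohydrin [(R)-2-(chloromethyl)oxirane]
Product: 5 (2R,14Z)-1-chlorotricos-14-en-2-ol, via Grignard reagent 4 (not isolated)
Conditions: Mg, THF, rt to 40 °C; then CuI (10 mol%), 3 (1.2 equiv), THF, −40 to −20 °C; sat. aq NH4Cl
Reagents that add atoms: none
Why: Copper-catalysed SN2 opening of a terminal epoxide by a Grignard reagent: under CuI catalysis the carbon nucleophile should attack the unsubstituted ring carbon of 3 in preference to the C–Cl carbon, and since no bond to the stereocenter is made or broken its configuration is carried unchanged into 5 (descriptor stays R).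

**Step 3**
Reactants: 5 (2R,14Z)-1-chlorotricos-14-en-2-ol
Product: 7 (4R,16Z)-pentacos-16-en-1-yn-4-ol, via epoxide 6 (not isolated)
Conditions: LiC≡CH·H2NCH2CH2NH2 (3.5 equiv), DMSO–THF, 0 °C to rt; then H2O
Reagents that add atoms: lithium acetylide–ethylenediamine complex, [Li+].[C-]#C.NCCN
Why: Base-induced Williamson closure of the chlorohydrin to the terminal epoxide, then SN2 alkynylation at its unsubstituted carbon by the acetylide; neither event touches the carbinol carbon, so it stays (R).

**Step 4**
Reactants: 7 (4R,16Z)-pentacos-16-en-1-yn-4-ol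
Product: 8 (4R,16Z)-pentacos-16-en-1-yn-4-yl acetate
Conditions: Ac2O, Et3N, DMAP (5 mol%), CH2Cl2, 0 °C to rt
Reagents that add atoms: acetic anhydride, CC(=O)OC(C)=O
Why: DMAP-catalysed O-acetylation of a secondary alcohol, with retention, installs the acetyl group whose carbonyl carbon and methyl group become C6 and its CH3.

**Step 5**
Reactants: 8 (4R,16Z)-pentacos-16-en-1-yn-4-yl acetate
Product: 10 (R)-2-[(Z)-henicos-12-en-1-yl]-6-methyl-2,3-dihydro-4H-pyran-4-one, via aurated dioxanium triflimide 9 (not isolated)
Conditions: Ph3PAuNTf2 (5 mol%), 4 Å MS, dry ClCH2CH2Cl (0.05 M), 60 °C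
Reagents that add atoms: none
Why: Proposed new method: the cationic monovalent gold catalyst should activate the terminal alkyne so that the acetate carbonyl oxygen adds anti to gold at the internal alkyne carbon (future C4), giving the aurated 2-methyl-1,3-dioxan-2-ylium 9; with no proton source present, its aurated enol-ether carbon (future C5) should then attack the dioxanium carbon (future C6) through a four-membered oxete-like transition structure, and cleavage of the bond from C6 to the former carbonyl oxygen with release of the gold cation leaves the C4 ketone and the C5=C6 enol ether (a net intramolecular alkyne–ester carbonyl metathesis, that is a Petasis–Ferrier-type 1,3 oxygen-to-carbon shift at the acyl oxidation level). The closest known reaction types are the gold-catalysed 6-exo-dig cyclisation of homopropargyl carbonates and amides (the latter followed by Ferrier rearrangement to piperidin-4-ones), the gold-catalysed Petasis–Ferrier-type cyclisation of homopropargylic acetals to tetrahydropyran-4-ones, the gold-mediated 1,3 O-to-C acyl shift through an oxetenium array, and Lewis-acid alkyne–carbonyl metathesis of ketones and aldehydes. The temporary dioxanium ring closes 6-exo-dig, and the pyranone ring closes by C5–C6 bond formation in a 6-(enolendo)-endo-trig sense across the O–C–O bridge, which is broken in the same event. No new stereocenter is formed, and C2 keeps its (R) configuration because none of its bonds is broken. The step needs Markovnikov regioselectivity of the oxygen attack, secured by the terminal alkyne and the 1,3-placement of acetoxy and alkynyl groups (6-exo over 7-endo), and carbon attack in preference to protodeauration, secured by the aprotic sieve-dried medium and the absence of O–H or N–H groups in 8. The remote Z-alkene should not compete, because the catalyst binds the alkyne preferentially and neither radicals nor strong acid are present.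

**Compound list**

1 | (Z)-icos-11-en-1-ol | CCCCCCCC/C=C\CCCCCCCCCCO | starting material
2 | (Z)-1-bromoicos-11-ene | CCCCCCCC/C=C\CCCCCCCCCCBr | intermediate
3 | (R)-epichlorohydrin, (R)-2-(chloromethyl)oxirane | ClC[C@H]1CO1 | starting material
4 | (Z)-icos-11-en-1-ylmagnesium bromide | CCCCCCCC/C=C\CCCCCCCCCC[Mg]Br | intermediate (not isolated)
5 | (2R,14Z)-1-chlorotricos-14-en-2-ol | CCCCCCCC/C=C\CCCCCCCCCCC[C@@H](O)CCl | intermediate
6 | (R)-2-[(Z)-henicos-12-en-1-yl]oxirane | CCCCCCCC/C=C\CCCCCCCCCCC[C@@H]1CO1 | intermediate (not isolated)
7 | (4R,16Z)-pentacos-16-en-1-yn-4-ol | CCCCCCCC/C=C\CCCCCCCCCCC[C@@H](O)CC#C | intermediate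
8 | (4R,16Z)-pentacos-16-en-1-yn-4-yl acetate | CCCCCCCC/C=C\CCCCCCCCCCC[C@@H](OC(C)=O)CC#C | intermediate
9 | (4R)-4-[(Z)-henicos-12-en-1-yl]-2-methyl-6-[(E)-(triphenylphosphine)gold-methylidene]-1,3-dioxan-2-ylium bis(trifluoromethanesulfonyl)imide | C[C+]1O[C@H](CCCCCCCCCCC/C=C\CCCCCCCC)C/C(=C\[Au-][P+](c2ccccc2)(c2ccccc2)c2ccccc2)O1.[N-](S(=O)(=O)C(F)(F)F)S(=O)(=O)C(F)(F)F | intermediate (not isolated)
10 | (R)-2-[(Z)-henicos-12-en-1-yl]-6-methyl-2,3-dihydro-4H-pyran-4-one | CCCCCCCC/C=C\CCCCCCCCCCC[C@@H]1CC(=O)C=C(C)O1 | target

**Step count**

Total step count: 5. Longest linear sequence: 5 steps (1 to 10).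

**Steps most likely to fail**

Step 5 (proposed new method). The aurated dioxanium may be diverted by adventitious water or protons into net hydration instead of the carbon–carbon bond-forming shift, or the catalyst may rest as an unreactive gold acetylide of the terminal alkyne. The fallback uses known chemistry, sets out from compound 8 and returns at compound 10.
- Deliberate gold-catalysed Markovnikov hydration, assisted by the acetate carbonyl (Ph3PAuNTf2 2 mol%, H2O 3 equiv, 1,4-dioxane, rt), should give (4R,16Z)-2-oxopentacos-16-en-4-yl acetate F1.
- LiN(SiMe3)2 (2.2 equiv), THF, −78 °C should deprotonate the methyl group and transfer the acetyl group from oxygen to carbon (intramolecular Claisen condensation of the aliphatic Baker–Venkataraman type), giving (6R,18Z)-6-hydroxyheptacos-18-ene-2,4-dione F2.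
- TsOH (cat.), toluene, rt should cyclodehydrate F2 to the dihydropyranone 10.
- Material that strays along the hydration path in step 5 is F1 itself and can be fed into this sequence.

Step 2. Competing attack of the Grignard reagent at the C–Cl carbon of epichlorohydrin would erode the enantiomeric purity, and Wurtz-type homocoupling would consume the bromide. In the fallback the stereocenter is secured by kinetic resolution instead of the chiral pool; it sets out from compound 2 and returns at compound 6.
- Grignard reagent 4 is trapped with ethylene oxide (THF, 0 °C) to give (Z)-docos-13-en-1-ol F3, which is erucyl alcohol and can also be bought.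
- Dess–Martin periodinane, CH2Cl2 gives (Z)-docos-13-enal F4.
- Corey–Chaykovsky methylenation (Me3S+ I−, NaH, DMSO–THF) gives racemic 2-[(Z)-henicos-12-en-1-yl]oxirane F5.
- Jacobsen hydrolytic kinetic resolution with (R,R)-(salen)Co(OAc) (salen = N,N′-bis(3,5-di-tert-butylsalicylidene)-1,2-cyclohexanediaminate; 0.5 mol%, 0.55 equiv H2O) should leave the (R)-epoxide 6. The (S)-enantiomer is hydrolysed to (2S,14Z)-tricos-14-ene-1,2-diol F6, which is removed by chromatography.
- Isolated 6 is then opened with lithium acetylide as in step 3.

Step 3. The strongly basic one-pot closure and alkynylation may suffer from migration of the triple bond, elimination, or stalling at the epoxide. The fallback separates the two events and runs the alkynylation under Lewis-acid activation with a protected alkyne; it sets out from compound 5 and returns at compound 7.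
- K2CO3, MeOH, rt closes 5 to epoxide 6, which is isolated.
- LiC≡CSiMe3, BF3·OEt2, THF, −78 °C (Yamaguchi–Hirao alkynylation) should give (4R,16Z)-1-(trimethylsilyl)pentacos-16-en-1-yn-4-ol F7.
- K2CO3, MeOH removes the silyl group to give 7.

**Further compounds**

F1 | step 5 | (4R,16Z)-2-oxopentacos-16-en-4-yl acetate | CCCCCCCC/C=C\CCCCCCCCCCC[C@@H](OC(C)=O)CC(C)=O
F2 | step 5 | (6R,18Z)-6-hydroxyheptacos-18-ene-2,4-dione | CCCCCCCC/C=C\CCCCCCCCCCC[C@@H](O)CC(=O)CC(C)=O
F3 | step 2 | (Z)-docos-13-en-1-ol | CCCCCCCC/C=C\CCCCCCCCCCCCO
F4 | step 2 | (Z)-docos-13-enal | CCCCCCCC/C=C\CCCCCCCCCCCC=O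
F5 | step 2 | rac-2-[(Z)-henicos-12-en-1-yl]oxirane | CCCCCCCC/C=C\CCCCCCCCCCCC1CO1
F6 | step 2 | (2S,14Z)-tricos-14-ene-1,2-diol | CCCCCCCC/C=C\CCCCCCCCCCC[C@H](O)CO
F7 | step 3 | (4R,16Z)-1-(trimethylsilyl)pentacos-16-en-1-yn-4-ol | CCCCCCCC/C=C\CCCCCCCCCCC[C@@H](O)CC#C[Si](C)(C)C
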